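Assumption (remark on the chemistry): Locants are C1'–C6' for ring A (C1' bears the carbonyl) and C1''–C8'' for the side chain counted from the ring; C2'' is R in 8, 9, 13, 14 and 15 (in 8 boron ranks below both carbon substituents, so the letter stays R although the priority order differs); the chiral bisphosphine of step 3 is (SP,S'P)-1,1'-bis[bis(4-methoxy-3,5-dimethylphenyl)phosphino]-2,2'-bis[(R)-α-(dimethylamino)benzyl]ferrocene (MandyPhos type), assumed to favour the R boronate, and its mirror-image ligand is used if the first run shows the opposite sense.

## Structural features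

The target is a 2',4,4'-trihydroxychalcone. Ring A carries the enone carbonyl at C1', hydroxyls at C2' and C4', and a ten-carbon chain on C3', the carbon between the two oxygens. Ring B is a para-hydroxyphenyl group joined through the E-configured Cα=Cβ bond. The chain reads C1''H2–C2''H(OH)–C3''(=CH2)–C4''H2–C5''H2–C6''H=C7''(CH3)2, a geranyl unit oxidised at C2'' with its first olefin moved to the exocyclic position. C2'' (R) is the only stereocentre; it is allylic and homobenzylic and has no neighbouring stereocentre to lean on. The fragile groups are the secondary allylic alcohol next to a 1,1-disubstituted olefin and ortho to two phenols (acid can close a chroman or dihydrofuran), the trisubstituted olefin (acid and electrophiles), and the 2'-hydroxy enone (conjugate addition, flavanone closure). The real difficulty is to set C2'' in absolute terms while attaching a hindered substituent at C3' between two oxygen functions and keeping two different olefins intact; regiocontrolled acylation at C1' and a gentle final deprotection come second. The key step exploits the fact that the two-carbon unit C1''–C2'' lies between aryl carbon C3' of ring A and alkenyl carbon C3''. This is the pattern left when a vinylboron unit takes an aryl group on its terminal carbon and a migrating alkenyl group on its boron-bearing carbon, and the C2''–B bond then becomes the C2''–O bond.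

## Logic of the disconnections

**15 from 14.** Only the three aryl O–CH2 acetal bonds on O2', O4' and O4 are cut. They are cut last because free phenols would quench every organometallic step and the 2'-hydroxy enone is the most delicate array in the molecule. The gain is in handling: 14 has no acidic proton other than one alcohol. The forward step must remove three acetals with acid mild enough to spare the allylic alcohol, both olefins and the enone.

**14 from 9 and 12.** The C1'–C(=O) bond is cut. C1' (equivalent to C5') is the only kind of ring position in 9 that is ortho to an acetal oxygen, so it can be made a carbanion by directed metalation, and 12 delivers the whole E enone with ring B in one C–C bond formation. The cut splits the chalcone into its two natural halves and makes the route convergent. The forward step must lithiate C1' in the presence of the C2'' hydroxyl. That hydroxyl is carried as its lithium alkoxide in 13, which saves a protecting step and avoids an acidic α-silyloxy allylic C–H or a β-silyloxy benzylic anion. The aryllithium must then add to the amide carbonyl and not to the olefin.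

**12 from 11, and 11 from 10.** One O–CH2 acetal bond and the amide C–N bond are cut. The reason is to have an acyl donor that stops at the ketone stage and a phenol that is inert to aryllithium. Both steps are routine; the only demand is that the acylation of the amine outruns acylation of the free phenol.

**9 from 8.** The C2''–O bond is traced back to a C2''–B bond. A C–B bond is the form in which this stereocentre can be made catalytically, and it oxidises with retention. No simplification of the skeleton results, but the stereochemical problem passes to the step before. The forward oxidation must proceed without allylic transposition and without touching either olefin.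

**8 from 2, 5 and 6 by way of 7.** Two bonds are cut at once, C3'–C1'' and C2''–C3''. The cut is made here because it turns the whole left half of the target into three achiral pieces: a ring A halide, a two-carbon vinylboron unit and an eight-carbon alkenyl nucleophile. The single stereocentre is then created in the same operation, and the branched olefin enters intact. The forward step demands that palladium activate the vinyl and not the branched alkenyl group of 7, that the 1,2-shift outrun direct transmetalation, that the face of the vinyl group be selected by the ligand, and that a doubly ortho-substituted aryl–palladium centre still turn over. For that reason the iodide (easiest oxidative addition) is kept, a triflate salt is added to remove halide from palladium, and no free organolithium is allowed to remain when 2 is added.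

**6 from 4, and 4 from 3.** The C3''–Li bond is traced to a C=N bond and then to the ketone carbonyl. A methyl ketone is the cheapest source of a 2-metallated 1-alkene, and the sulfonylhydrazone route fixes the double bond on the methyl side. The forward step needs deprotonation at the methyl group (secured by the hydrazone geometry) and a small deficit of base so that no alkyllithium survives.

**2 from 1.** The two O–CH2 acetal bonds are cut. The acetals make the phenols inert in step 3 and later direct the metalation; the forward step is a plain double O-alkylation.

## Other disconnections considered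

**Alternative 1:** The cut runs through ring A itself, at C1'–C2' and C5'–C6', so that the ring is built last around a finished side chain.
- Forward step: the 2-alkylated 1-methoxy-1,3-bis(trimethylsilyloxy)diene A2, made by double silylation of the 2-alkylacetoacetate A1, would undergo a thermal [4+2] cycloaddition with the terminal ynone A3. The CH2 terminus of A2 bonds to the alkyne CH (C5'–C6') and the ketene-acetal carbon to the carbonyl-bearing alkyne carbon (C1'–C2'). Loss of methanol or its silyl ether would aromatise the adduct to A4 after aqueous work-up.
- In its favour: the positions of all four ring A substituents follow from the polarity of the partners, and no aryl metalation is needed. The end game would be a fluoride desilylation, which is kinder to the hydroxy-diene chain than the acid of step 8; on this point the alternative is the better plan.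
- Against it here: it does nothing for C2'', which must still be made enantioselectively and then homologated into A1 over several steps on a fragile chain. A2 is a hydrolytically labile, fully substituted diene whose 2-alkyl group slows cycloaddition. A3 is a cross-conjugated ynone–enone that offers a second acceptor site and is prone to polymerise on heating.
- Comparison: a metal-free pericyclic step is free of the catalyst-inhibition questions of step 3, which is an advantage. Structurally it builds the easy part (an arene) and leaves the hard part (the stereocentre) to other chemistry. It is equal in convergence and clearly longer in steps.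

**Alternative 2:** The cut is the C2''–O bond, made together with a temporary C3''–O bond by hydroxyl-directed epoxidation.
- Forward step: the E allylic alcohol A5, whose CH2OH is the latent exocyclic methylene, would be epoxidised under Sharpless conditions (Ti(OiPr)4 A6, D-(−)-diisopropyl tartrate A7, tert-butyl hydroperoxide A8) to the (2R,3R)-epoxy alcohol A9. Conversion of the primary alcohol into a halide and zinc-induced reductive opening would then unveil the 1,1-disubstituted olefin and the R carbinol, that is 9.
- In its favour: face selectivity of this epoxidation is among the most predictable for E trisubstituted primary allylic alcohols, the directing hydroxyl makes it blind to the remote olefin, and the catalyst is cheap. In predictability of enantiocontrol and in reagent cost it is the better of the two plans.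
- Against it here: A5 needs a geometrically pure trisubstituted olefin with three different carbon substituents, itself a multi-step problem. The aryl–C1'' bond must be made separately, and two functional-group steps follow the epoxidation.
- Comparison: both plans reach 9 and share the end game, so they differ only on the way to 9. That is about two operations from the building blocks in the chosen route against an estimated six to eight here. The epoxidation makes a C–O bond and the stereocentre; step 3 makes two C–C bonds and the stereocentre.

**Alternative 3:** The cut isolates the carbonyl carbon: C1'–C(=O) and C(=O)–Cα are made in one step.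
- Forward step: the C1' iodide A10 (side chain in place, C2''–O silylated), carbon monoxide A11 and 4-acetoxystyrene A12 would be joined by a carbonylative Heck reaction (Pd(OAc)2 with a bulky phosphine) to give the fully protected chalcone A13, with the E enone formed directly.
- In its favour: ring B enters as a cheap styrene with no separate amide fragment, the enone geometry follows from syn β-hydride elimination, and no organolithium meets an unsaturated carbonyl compound. In the preparation of the ring B piece it is the better plan, and in convergence it is equal.
- Against it here: A10 is most sensibly made by the same C1' lithiation as in step 7, quenched with iodine, because electrophilic iodination would attack the olefins. The metalation is therefore not avoided but followed by an extra step. Direct arylation of the styrene without CO insertion competes, hydridopalladium species may isomerise the side-chain olefins, and three kinds of protecting group (acetal, silyl, acetate) lengthen the end game.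
- Comparison: the alternative replaces a stoichiometric carbanion addition by a catalytic three-component step, but it is at least one step longer and adds a second palladium step with its own selectivity question. The stereocentre would still come from step 3.

Key step: step 3

## Route

Step 1
Reactants: 1 2-iodoresorcinol
Product: 2 2-iodo-1,3-bis(methoxymethoxy)benzene
Conditions: MOMCl (2.5 equiv), i-Pr2NEt (3 equiv), CH2Cl2, 0 °C to rt
Reagents that add atoms: chloromethyl methyl ether (MOMCl), COCCl
Why: Double O-alkylation of the phenols by the chloromethyl ether under amine base (Williamson-type acetal ether formation) should be clean; the aryl iodide is inert and no stereocentre is involved.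

Step 2
Reactants: 3 6-methylhept-5-en-2-one
Product: 4 (E)-N'-(6-methylhept-5-en-2-ylidene)-2,4,6-tri(propan-2-yl)benzenesulfonohydrazide
Conditions: 2,4,6-triisopropylbenzenesulfonohydrazide (1.0 equiv), MeOH, cat. HCl, rt
Reagents that add atoms: 2,4,6-triisopropylbenzenesulfonohydrazide, CC(C)c1cc(C(C)C)c(S(=O)(=O)NN)c(C(C)C)c1
Why: Acid-catalysed hydrazone formation from a methyl ketone should give mainly the E isomer, in which the N–N bond lies syn to the methyl group, the geometry that later directs deprotonation to the methyl carbon; the trisubstituted olefin is untouched at room temperature.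

Step 3
Reactants: 4 (E)-N'-(6-methylhept-5-en-2-ylidene)-2,4,6-tri(propan-2-yl)benzenesulfonohydrazide, 5 vinylboronic acid pinacol ester, 2 2-iodo-1,3-bis(methoxymethoxy)benzene
Product: 8 2-[(2R)-1-[2,6-bis(methoxymethoxy)phenyl]-7-methyl-3-methylideneoct-6-en-2-yl]-4,4,5,5-tetramethyl-1,3,2-dioxaborolane, via alkenyllithium 6 (not isolated), via bis(alkenyl)borate 7 (not isolated)
Conditions: 4 (1.35 equiv), n-BuLi (1.95 equiv per 4), THF, −78 to 0 °C; 5 (1.4 equiv), −78 °C to rt; then 2 (1.0 equiv), Pd(OAc)2 (3 mol %), (SP,S'P)-1,1'-bis[bis(4-methoxy-3,5-dimethylphenyl)phosphino]-2,2'-bis[(R)-α-(dimethylamino)benzyl]ferrocene (3.6 mol %), KOTf (2 equiv), THF, 60 °C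
Reagents that add atoms: n-butyllithium, [Li]CCCC (supplies only the lithium of 6 and 7; 8 holds atoms of 4, 5 and 2 alone)
Why: In a Shapiro reaction n-BuLi removes the N–H proton and a proton of the syn methyl group of 4, and loss of sulfinate and N2 at 0 °C should give 6, which adds to the boron of 5 to form borate 7; the slight deficit of n-BuLi and the slight excess of 5 ensure that no free organolithium meets 2. Zerovalent palladium inserts into the C3'–I bond of 2, KOTf removes iodide as KI, and the cationic aryl complex of divalent palladium binds the unsubstituted vinyl group of 7. This binding induces anti 1,2-migration of the branched alkenyl group from boron to C2'' while palladium bonds to C1'', and reductive elimination then forms C3'–C1''. The closest known reaction type is the palladium-catalysed enantioselective conjunctive cross-coupling of bis(alkenyl)borates with aryl electrophiles in the presence of a triflate salt. No ring is closed. The new stereocentre C2'' is set in the metallate shift by the chiral ferrocenyl bisphosphine, which selects the face of the bound vinyl group and should give the R boronate. The step needs palladium to choose the vinyl over the 1,1-disubstituted alkenyl group as its olefin ligand, which the smaller size of vinyl secures, and it needs the shift to outrun direct alkenyl transfer, which the halide-free cationic palladium centre favours. The acetals, the trisubstituted olefin and the C–B bond should survive the neutral conditions at 60 °C.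

Step 4
Reactants: 8 2-[(2R)-1-[2,6-bis(methoxymethoxy)phenyl]-7-methyl-3-methylideneoct-6-en-2-yl]-4,4,5,5-tetramethyl-1,3,2-dioxaborolane
Product: 9 (2R)-1-[2,6-bis(methoxymethoxy)phenyl]-7-methyl-3-methylideneoct-6-en-2-ol
Conditions: NaBO3·4H2O (4 equiv), THF/H2O 1:1, rt
Reagents that add atoms: sodium perborate, [Na+].[O-]OB=O
Why: Perborate oxidation of a C–B bond proceeds by addition of the peroxide to boron and 1,2-migration of C2'' to oxygen with retention and without allylic transposition, so the R boronate should give the R alcohol; the buffered, mildly basic medium leaves acetals and both olefins intact.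

Step 5
Reactants: 10 p-coumaric acid
Product: 11 (2E)-3-(4-hydroxyphenyl)-N-methoxy-N-methylprop-2-enamide
Conditions: MeNHOMe·HCl (1.2 equiv), EDC·HCl (1.2 equiv), HOBt (1.2 equiv), N-methylmorpholine (2.5 equiv), DMF, 0 °C to rt
Reagents that add atoms: N,O-dimethylhydroxylamine hydrochloride, CNOC.Cl
Why: Carbodiimide/HOBt amide coupling should be selective because the amine outcompetes the free phenol for the active ester; the E olefin is not affected.

Step 6
Reactants: 11 (2E)-3-(4-hydroxyphenyl)-N-methoxy-N-methylprop-2-enamide
Product: 12 (2E)-N-methoxy-3-[4-(methoxymethoxy)phenyl]-N-methylprop-2-enamide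
Conditions: MOMCl (1.3 equiv), i-Pr2NEt (2 equiv), CH2Cl2, 0 °C to rt
Reagents that add atoms: chloromethyl methyl ether (MOMCl), COCCl
Why: O-alkylation of the phenol (acetal ether formation) removes the only acidic proton of the acyl donor; the amide and the olefin are inert.

Step 7
Reactants: 9 (2R)-1-[2,6-bis(methoxymethoxy)phenyl]-7-methyl-3-methylideneoct-6-en-2-ol, 12 (2E)-N-methoxy-3-[4-(methoxymethoxy)phenyl]-N-methylprop-2-enamide
Product: 14 (2E)-1-{3-[(2R)-2-hydroxy-7-methyl-3-methylideneoct-6-en-1-yl]-2,4-bis(methoxymethoxy)phenyl}-3-[4-(methoxymethoxy)phenyl]prop-2-en-1-one, via dilithiated alkoxide 13 (not isolated)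
Conditions: n-BuLi (2.2 equiv), THF, −20 to 0 °C; then 12 (1.4 equiv), −78 to −20 °C; aq. NH4Cl
Reagents that add atoms: n-butyllithium, [Li]CCCC (supplies only the lithium of 13)
Why: The first equivalent of n-BuLi forms the C2'' lithium alkoxide, which needs no protecting group and shuts off deprotonation at C2''; the second effects directed ortho-metalation at C1', the only kind of ring position ortho to an acetal director. The aryllithium should add to the carbonyl of the N-methoxy-N-methyl amide (Weinreb ketone synthesis), whose chelated adduct releases the E enone only on work-up, and the stereocentre is not touched.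

Step 8
Reactants: 14 (2E)-1-{3-[(2R)-2-hydroxy-7-methyl-3-methylideneoct-6-en-1-yl]-2,4-bis(methoxymethoxy)phenyl}-3-[4-(methoxymethoxy)phenyl]prop-2-en-1-one
Product: 15 (2E)-1-{2,4-dihydroxy-3-[(2R)-2-hydroxy-7-methyl-3-methylideneoct-6-en-1-yl]phenyl}-3-(4-hydroxyphenyl)prop-2-en-1-one
Conditions: HCl (ca. 1.5 M), MeOH/THF 3:1, 30–40 °C, monitored; then NaHCO3
Reagents that add atoms: none
Why: Acid-catalysed acetal exchange with methanol should remove the three aryl acetals as dimethoxymethane, the one ortho to the ketone first; dilute acid at mild temperature is chosen to spare the allylic alcohol, both olefins and the 2'-hydroxy enone. No bond to C2'' is broken, so the configuration is kept.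

## Compound list

1 | 2-iodoresorcinol (2-iodobenzene-1,3-diol) | Oc1cccc(O)c1I | starting material
2 | 2-iodo-1,3-bis(methoxymethoxy)benzene | COCOc1cccc(OCOC)c1I | intermediate
3 | 6-methylhept-5-en-2-one | CC(=O)CCC=C(C)C | starting material
4 | (E)-N'-(6-methylhept-5-en-2-ylidene)-2,4,6-tri(propan-2-yl)benzenesulfonohydrazide | CC(C)=CCC/C(C)=N/NS(=O)(=O)c1c(C(C)C)cc(C(C)C)cc1C(C)C | intermediate
5 | vinylboronic acid pinacol ester (2-ethenyl-4,4,5,5-tetramethyl-1,3,2-dioxaborolane) | C=CB1OC(C)(C)C(C)(C)O1 | starting material
6 | (6-methylhepta-1,5-dien-2-yl)lithium | [Li]C(=C)CCC=C(C)C | intermediate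
7 | lithium ethenyl(6-methylhepta-1,5-dien-2-yl)(2,3-dimethylbutane-2,3-diolato)borate | C=C[B-]1(C(=C)CCC=C(C)C)OC(C)(C)C(C)(C)O1.[Li+] | intermediate
8 | 2-[(2R)-1-[2,6-bis(methoxymethoxy)phenyl]-7-methyl-3-methylideneoct-6-en-2-yl]-4,4,5,5-tetramethyl-1,3,2-dioxaborolane | C=C(CCC=C(C)C)[C@H](B1OC(C)(C)C(C)(C)O1)Cc2c(OCOC)cccc2OCOC | intermediate
9 | (2R)-1-[2,6-bis(methoxymethoxy)phenyl]-7-methyl-3-methylideneoct-6-en-2-ol | C=C(CCC=C(C)C)[C@H](O)Cc1c(OCOC)cccc1OCOC | intermediate
10 | p-coumaric acid ((2E)-3-(4-hydroxyphenyl)prop-2-enoic acid) | O=C(O)/C=C/c1ccc(O)cc1 | starting material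
11 | (2E)-3-(4-hydroxyphenyl)-N-methoxy-N-methylprop-2-enamide | CON(C)C(=O)/C=C/c1ccc(O)cc1 | intermediate
12 | (2E)-N-methoxy-3-[4-(methoxymethoxy)phenyl]-N-methylprop-2-enamide | CON(C)C(=O)/C=C/c1ccc(OCOC)cc1 | intermediate
13 | lithium (2R)-1-[3-lithio-2,6-bis(methoxymethoxy)phenyl]-7-methyl-3-methylideneoct-6-en-2-olate | C=C(CCC=C(C)C)[C@H](O[Li])Cc1c(OCOC)ccc([Li])c1OCOC | intermediate
14 | (2E)-1-{3-[(2R)-2-hydroxy-7-methyl-3-methylideneoct-6-en-1-yl]-2,4-bis(methoxymethoxy)phenyl}-3-[4-(methoxymethoxy)phenyl]prop-2-en-1-one | C=C(CCC=C(C)C)[C@H](O)Cc1c(OCOC)ccc(C(=O)/C=C/c2ccc(OCOC)cc2)c1OCOC | intermediate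
15 | (2E)-1-{2,4-dihydroxy-3-[(2R)-2-hydroxy-7-methyl-3-methylideneoct-6-en-1-yl]phenyl}-3-(4-hydroxyphenyl)prop-2-en-1-one | C=C(CCC=C(C)C)[C@H](O)Cc1c(O)ccc(C(=O)/C=C/c2ccc(O)cc2)c1O | target

## Step count and least certain steps

Total step count: 8. Longest linear sequence: 5 steps (steps 2, 3, 4, 7 and 8, from 3 to 15).

**Step 3 (key step).** The most likely failure is inhibition of the cationic palladium centre by iodide or by the sulfinate left from the Shapiro reaction, combined with slow turnover at the doubly ortho-substituted aryl–palladium centre. Direct alkenyl transfer (plain cross-coupling) or protodeboronation would then overtake the metallate shift, and face selectivity could also fall short with this hindered aryl group. A bulkier diol on boron or a sulfinate-free preparation of 6 would be tried first as adjustments within the same step. The fallback changes the approach to a ketone reduction and runs from 2 to 9: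
- Iodine–lithium exchange on 2 (n-BuLi, THF, −78 °C) and opening of ethylene oxide with BF3·OEt2 would give 2-[2,6-bis(methoxymethoxy)phenyl]ethan-1-ol F1.
- Dess–Martin oxidation would give [2,6-bis(methoxymethoxy)phenyl]acetaldehyde F2.
- Addition of 6 (made from 4 as in step 3) at −78 °C would give racemic 1-[2,6-bis(methoxymethoxy)phenyl]-7-methyl-3-methylideneoct-6-en-2-ol F3.
- A second Dess–Martin oxidation would give 1-[2,6-bis(methoxymethoxy)phenyl]-7-methyl-3-methylideneoct-6-en-2-one F4.
- Corey–Bakshi–Shibata reduction of F4 with (S)-1-methyl-3,3-diphenyltetrahydro-1H,3H-pyrrolo[1,2-c][1,3,2]oxazaborole and catecholborane at low temperature would return 9. The branched alkenyl group is expected to act as the larger carbonyl substituent, which gives the R alcohol.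

**Step 7.** The most likely failures are incomplete or misdirected metalation (competing deprotonation at benzylic C1'' or at an allylic position, or sluggish reaction of the aggregated alkoxide) and conjugate instead of carbonyl addition to 12. The fallback replaces C–H lithiation by bromine–lithium exchange and runs from 2 to 13:
- Bromination of 2 with NBS in MeCN would give 1-bromo-3-iodo-2,4-bis(methoxymethoxy)benzene F5.
- F5 would replace 2 in step 3, where oxidative addition at C–I should precede that at C–Br, to give 2-[(2R)-1-[3-bromo-2,6-bis(methoxymethoxy)phenyl]-7-methyl-3-methylideneoct-6-en-2-yl]-4,4,5,5-tetramethyl-1,3,2-dioxaborolane F6.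
- Perborate oxidation as in step 4 would give (2R)-1-[3-bromo-2,6-bis(methoxymethoxy)phenyl]-7-methyl-3-methylideneoct-6-en-2-ol F7.
- Treatment of F7 with n-BuLi (1 equiv, −78 °C, alkoxide formation) and then t-BuLi (2 equiv) would give 13, which is acylated with 12 as in step 7.

**Step 8.** The most likely failures are acid-promoted cyclisation of a freed ortho phenol onto the protonated 1,1-disubstituted olefin or the ionised allylic alcohol, closure of the 2'-hydroxy enone to a flavanone, and incomplete cleavage of the C4' acetal under conditions mild enough to avoid these. The fallback replaces the acid-labile acetals by fluoride-labile groups and runs from 1 to 15: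
- Protection of 1 with 2-(trimethylsilyl)ethoxymethyl chloride and i-Pr2NEt would give 2-iodo-1,3-bis{[2-(trimethylsilyl)ethoxy]methoxy}benzene F8.
- F8 taken through steps 3 and 4 would give 2-[(2R)-1-(2,6-bis{[2-(trimethylsilyl)ethoxy]methoxy}phenyl)-7-methyl-3-methylideneoct-6-en-2-yl]-4,4,5,5-tetramethyl-1,3,2-dioxaborolane F9 and then (2R)-1-(2,6-bis{[2-(trimethylsilyl)ethoxy]methoxy}phenyl)-7-methyl-3-methylideneoct-6-en-2-ol F10.
- Silylation of 11 (TBSCl, imidazole) would give (2E)-3-{4-[(tert-butyldimethylsilyl)oxy]phenyl}-N-methoxy-N-methylprop-2-enamide F11.
- The conditions of step 7 applied to F10 and F11 would give (2E)-3-{4-[(tert-butyldimethylsilyl)oxy]phenyl}-1-{3-[(2R)-2-hydroxy-7-methyl-3-methylideneoct-6-en-1-yl]-2,4-bis{[2-(trimethylsilyl)ethoxy]methoxy}phenyl}prop-2-en-1-one F12.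
- TBAF in THF/DMPU at about 50 °C would remove all three groups from F12 without acid and give 15.

## Further compounds

F1 | step 3 | 2-[2,6-bis(methoxymethoxy)phenyl]ethan-1-ol | OCCc1c(OCOC)cccc1OCOC
F2 | step 3 | [2,6-bis(methoxymethoxy)phenyl]acetaldehyde | O=CCc1c(OCOC)cccc1OCOC
F3 | step 3 | racemic 1-[2,6-bis(methoxymethoxy)phenyl]-7-methyl-3-methylideneoct-6-en-2-ol | C=C(CCC=C(C)C)C(O)Cc1c(OCOC)cccc1OCOC
F4 | step 3 | 1-[2,6-bis(methoxymethoxy)phenyl]-7-methyl-3-methylideneoct-6-en-2-one | C=C(CCC=C(C)C)C(=O)Cc1c(OCOC)cccc1OCOC
F5 | step 7 | 1-bromo-3-iodo-2,4-bis(methoxymethoxy)benzene | COCOc1ccc(Br)c(OCOC)c1I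
F6 | step 7 | 2-[(2R)-1-[3-bromo-2,6-bis(methoxymethoxy)phenyl]-7-methyl-3-methylideneoct-6-en-2-yl]-4,4,5,5-tetramethyl-1,3,2-dioxaborolane | C=C(CCC=C(C)C)[C@H](B1OC(C)(C)C(C)(C)O1)Cc2c(OCOC)ccc(Br)c2OCOC
F7 | step 7 | (2R)-1-[3-bromo-2,6-bis(methoxymethoxy)phenyl]-7-methyl-3-methylideneoct-6-en-2-ol | C=C(CCC=C(C)C)[C@H](O)Cc1c(OCOC)ccc(Br)c1OCOC
F8 | step 8 | 2-iodo-1,3-bis{[2-(trimethylsilyl)ethoxy]methoxy}benzene | C[Si](C)(C)CCOCOc1cccc(OCOCC[Si](C)(C)C)c1I
F9 | step 8 | 2-[(2R)-1-(2,6-bis{[2-(trimethylsilyl)ethoxy]methoxy}phenyl)-7-methyl-3-methylideneoct-6-en-2-yl]-4,4,5,5-tetramethyl-1,3,2-dioxaborolane | C=C(CCC=C(C)C)[C@H](B1OC(C)(C)C(C)(C)O1)Cc2c(OCOCC[Si](C)(C)C)cccc2OCOCC[Si](C)(C)C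
F10 | step 8 | (2R)-1-(2,6-bis{[2-(trimethylsilyl)ethoxy]methoxy}phenyl)-7-methyl-3-methylideneoct-6-en-2-ol | C=C(CCC=C(C)C)[C@H](O)Cc1c(OCOCC[Si](C)(C)C)cccc1OCOCC[Si](C)(C)C
F11 | step 8 | (2E)-3-{4-[(tert-butyldimethylsilyl)oxy]phenyl}-N-methoxy-N-methylprop-2-enamide | CON(C)C(=O)/C=C/c1ccc(O[Si](C)(C)C(C)(C)C)cc1
F12 | step 8 | (2E)-3-{4-[(tert-butyldimethylsilyl)oxy]phenyl}-1-{3-[(2R)-2-hydroxy-7-methyl-3-methylideneoct-6-en-1-yl]-2,4-bis{[2-(trimethylsilyl)ethoxy]methoxy}phenyl}prop-2-en-1-one | C=C(CCC=C(C)C)[C@H](O)Cc1c(OCOCC[Si](C)(C)C)ccc(C(=O)/C=C/c2ccc(O[Si](C)(C)C(C)(C)C)cc2)c1OCOCC[Si](C)(C)C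
A1 | alternative 1 | methyl 2-[(2R)-2-[(tert-butyldimethylsilyl)oxy]-7-methyl-3-methylideneoct-6-en-1-yl]-3-oxobutanoate | COC(=O)C(C[C@@H](O[Si](C)(C)C(C)(C)C)C(=C)CCC=C(C)C)C(C)=O
A2 | alternative 1 | 2-alkyl-1-methoxy-1,3-bis(trimethylsilyloxy)buta-1,3-diene carrying the (2R)-2-[(tert-butyldimethylsilyl)oxy]-7-methyl-3-methylideneoct-6-en-1-yl group | C=C(O[Si](C)(C)C)C(C[C@@H](O[Si](C)(C)C(C)(C)C)C(=C)CCC=C(C)C)=C(OC)O[Si](C)(C)C
A3 | alternative 1 | (1E)-1-{4-[(tert-butyldimethylsilyl)oxy]phenyl}pent-1-en-4-yn-3-one | C#CC(=O)/C=C/c1ccc(O[Si](C)(C)C(C)(C)C)cc1
A4 | alternative 1 | target as its C2''-O and ring B bis(tert-butyldimethylsilyl) ether | C=C(CCC=C(C)C)[C@H](O[Si](C)(C)C(C)(C)C)Cc1c(O)ccc(C(=O)/C=C/c2ccc(O[Si](C)(C)C(C)(C)C)cc2)c1O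
A5 | alternative 2 | (2E)-2-{2-[2,6-bis(methoxymethoxy)phenyl]ethylidene}-6-methylhept-5-en-1-ol | OC/C(CCC=C(C)C)=C/Cc1c(OCOC)cccc1OCOC
A6 | alternative 2 | titanium tetraisopropoxide, Ti(OiPr)4 | CC(C)O[Ti](OC(C)C)(OC(C)C)OC(C)C
A7 | alternative 2 | D-(−)-diisopropyl tartrate (diisopropyl (2S,3S)-2,3-dihydroxybutanedioate) | CC(C)OC(=O)[C@@H](O)[C@H](O)C(=O)OC(C)C
A8 | alternative 2 | tert-butyl hydroperoxide | CC(C)(C)OO
A9 | alternative 2 | [(2R,3R)-3-{[2,6-bis(methoxymethoxy)phenyl]methyl}-2-(4-methylpent-3-en-1-yl)oxiran-2-yl]methanol | OC[C@@]1(CCC=C(C)C)O[C@@H]1Cc2c(OCOC)cccc2OCOC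
A10 | alternative 3 | tert-butyl{[(2R)-1-[3-iodo-2,6-bis(methoxymethoxy)phenyl]-7-methyl-3-methylideneoct-6-en-2-yl]oxy}dimethylsilane | C=C(CCC=C(C)C)[C@H](O[Si](C)(C)C(C)(C)C)Cc1c(OCOC)ccc(I)c1OCOC
A11 | alternative 3 | carbon monoxide | [C-]#[O+]
A12 | alternative 3 | 4-acetoxystyrene (4-ethenylphenyl acetate) | C=Cc1ccc(OC(C)=O)cc1
A13 | alternative 3 | fully protected chalcone (C2''-O silyl, ring A bis-acetal, ring B acetate) | C=C(CCC=C(C)C)[C@H](O[Si](C)(C)C(C)(C)C)Cc1c(OCOC)ccc(C(=O)/C=C/c2ccc(OC(C)=O)cc2)c1OCOC
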